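**Retrosynthetic overview**
1. Rings A and B are bought intact: ring A as acetophenone 1 (all four OMe groups and the future O1 in place), ring B as O-benzyl syringaldehyde 2.
2. C2–C3 disconnection: Claisen–Schmidt condensation of 1 with 2 (through aldol adduct 3) gives chalcone 4.
3. O1–C2 disconnection: ring C, the only ring that has to be built, is closed last by I2/DMSO oxidative cyclisation of 4 (through flavanone 5) to flavone 6.
4. End game: BCl3 cleaves the 4'-O-benzyl ether and, by chelation to C4=O, only the peri 5-OMe (through boron species 7) to give target 8.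

Assumption: the target is a planar, achiral flavone with no stereocentre, so "single enantiomer" needs no stereocontrol; 1 and 2 are taken as catalogue compounds.

**Step 1**
Reactants: 1 2'-hydroxy-3',4',5',6'-tetramethoxyacetophenone; 2 4-benzyloxy-3,5-dimethoxybenzaldehyde
Product: 4 (E)-4-benzyloxy-2'-hydroxy-3,5,3',4',5',6'-hexamethoxychalcone, via aldol adduct 3 (not isolated)
Conditions: KOH (50% aq., 10 equiv), EtOH, rt, 36 h; then 1 M HCl to pH 3
Reagents that add atoms: none
Why: Claisen–Schmidt (crossed aldol) condensation, in which the methyl-ketone enolate of 1 adds to the non-enolisable aldehyde 2 and aldol 3 dehydrates by E1cB to the conjugated, thermodynamically favoured E-enone, so no stereocentre is retained.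

**Step 2**
Reactants: 4 (E)-4-benzyloxy-2'-hydroxy-3,5,3',4',5',6'-hexamethoxychalcone
Product: 6 4'-benzyloxy-5,6,7,8,3',5'-hexamethoxyflavone, via flavanone 5 (not isolated)
Conditions: I2 (10 mol %), DMSO, 130 °C, 3 h
Reagents that add atoms: none
Why: I2/DMSO oxidative cyclisation, in which 6-endo oxa-Michael addition of the 2'-OH closes ring C as racemic flavanone 5 and iodine then dehydrogenates C2–C3 (erasing the transient C2 stereocentre) while DMSO as terminal oxidant regenerates the iodine.

**Step 3**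
Reactants: 6 4'-benzyloxy-5,6,7,8,3',5'-hexamethoxyflavone
Product: 8 5,4'-dihydroxy-6,7,8,3',5'-pentamethoxyflavone, via bis(dichloroboryloxy)flavone 7 (not isolated)
Conditions: BCl3 (1 M in CH2Cl2, 5 equiv), pentamethylbenzene (3 equiv), CH2Cl2, −78 °C 1 h then 0 °C 2 h; then H2O
Reagents that add atoms: none
Why: Lewis-acid ether cleavage, in which BCl3 removes the benzyl group at −78 °C (the benzyl cation is trapped by pentamethylbenzene in a Friedel–Crafts reaction) and, chelated between C4=O and the peri 5-OMe, cleaves only that methyl ether on warming; hydrolysis of 7 leaves no reagent atoms in 8.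

**Compound list**
1 | 2'-hydroxy-3',4',5',6'-tetramethoxyacetophenone [1-(2-hydroxy-3,4,5,6-tetramethoxyphenyl)ethan-1-one] | CC(=O)c1c(O)c(OC)c(OC)c(OC)c1OC | starting material
2 | 4-benzyloxy-3,5-dimethoxybenzaldehyde (O-benzyl syringaldehyde) | COc1cc(C=O)cc(OC)c1OCc1ccccc1 | starting material
3 | 3-(4-benzyloxy-3,5-dimethoxyphenyl)-3-hydroxy-1-(2-hydroxy-3,4,5,6-tetramethoxyphenyl)propan-1-one (aldol adduct, racemic, not isolated) | COc1cc(C(O)CC(=O)c2c(O)c(OC)c(OC)c(OC)c2OC)cc(OC)c1OCc1ccccc1 | intermediate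
4 | (E)-4-benzyloxy-2'-hydroxy-3,5,3',4',5',6'-hexamethoxychalcone [(E)-3-(4-benzyloxy-3,5-dimethoxyphenyl)-1-(2-hydroxy-3,4,5,6-tetramethoxyphenyl)prop-2-en-1-one] | COc1cc(/C=C/C(=O)c2c(O)c(OC)c(OC)c(OC)c2OC)cc(OC)c1OCc1ccccc1 | intermediate
5 | 4'-benzyloxy-5,6,7,8,3',5'-hexamethoxyflavanone [2-(4-benzyloxy-3,5-dimethoxyphenyl)-5,6,7,8-tetramethoxychroman-4-one] (racemic, not isolated) | COc1cc(C2CC(=O)c3c(OC)c(OC)c(OC)c(OC)c3O2)cc(OC)c1OCc1ccccc1 | intermediate
6 | 4'-benzyloxy-5,6,7,8,3',5'-hexamethoxyflavone [2-(4-benzyloxy-3,5-dimethoxyphenyl)-5,6,7,8-tetramethoxy-4H-chromen-4-one] | COc1cc(-c2cc(=O)c3c(OC)c(OC)c(OC)c(OC)c3o2)cc(OC)c1OCc1ccccc1 | intermediate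
7 | 5,4'-bis(dichloroboryloxy)-6,7,8,3',5'-pentamethoxyflavone (5-O–B chelated to C4=O, not isolated) | COc1cc(-c2cc(=O)c3c(OB(Cl)Cl)c(OC)c(OC)c(OC)c3o2)cc(OC)c1OB(Cl)Cl | intermediate
8 | 5,4'-dihydroxy-6,7,8,3',5'-pentamethoxyflavone (achiral) | COc1cc(-c2cc(=O)c3c(O)c(OC)c(OC)c(OC)c3o2)cc(OC)c1O | target

**Totals**
Total step count: 3. Longest linear sequence: 3 steps (1 or 2 → 4 → 6 → 8).

**Steps most likely to fail, most risky first**

The dual deprotection of step 3 is the main risk. Excess BCl3 or too much warming could also cleave the 6-OMe (next to the new 5-O–B chelate) or a 3'/5'-OMe (next to the 4'-O–B), and too little leaves the 5-OMe intact. The fallback sets out from 6 and comes back at 8, and makes the two deprotections orthogonal. The benzyl ether is first hydrogenolysed (H2 1 atm, 10% Pd/C, EtOAc/MeOH, rt; the flavone C2=C3 bond is not reduced under these conditions) to 4'-hydroxy-5,6,7,8,3',5'-hexamethoxyflavone F5. Only the peri 5-OMe is then cleaved under chelation control with AlCl3 in MeCN at rt, giving 8.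

The oxidative cyclisation of step 2 is next. Hot I2/DMSO may stall at the flavanone or partly cleave the benzyl ether or the 5-OMe; such ether-cleaved flavones still converge on 8 in step 3, but a messy mixture would cost yield. The fallback sets out from 4 and comes back at 6, and separates ring closure from oxidation. Chalcone 4 is cyclised with NaOAc in refluxing EtOH to isolated flavanone 5. This is α-brominated with CuBr2 (EtOAc/CHCl3, reflux) to 2-(4-benzyloxy-3,5-dimethoxyphenyl)-3-bromo-5,6,7,8-tetramethoxychroman-4-one F4. Dehydrobromination with K2CO3 in DMF at rt then gives flavone 6.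

The condensation of step 1 is the least risky of the three. The doubly ortho-substituted ketone 1 is hindered and may condense slowly; partial closure of 4 to flavanone 5 on work-up is harmless for step 2. The fallback sets out from 1 and 2 and comes back at 6, bypassing step 2, and replaces C=C formation by a Baker–Venkataraman acyl transfer. Aldehyde 2 is oxidised (NaClO2, NaH2PO4, 2-methyl-2-butene, t-BuOH/H2O) to 4-benzyloxy-3,5-dimethoxybenzoic acid F1. The phenol of 1 is esterified with it (EDC·HCl, DMAP, CH2Cl2) to 2-acetyl-3,4,5,6-tetramethoxyphenyl 4-benzyloxy-3,5-dimethoxybenzoate F2. Rearrangement with KOH in pyridine at 50 °C gives 1-(4-benzyloxy-3,5-dimethoxyphenyl)-3-(2-hydroxy-3,4,5,6-tetramethoxyphenyl)propane-1,3-dione F3. Cyclodehydration with catalytic p-TsOH in refluxing toluene then gives flavone 6.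

**Further compounds**
F1 | step 1 | 4-benzyloxy-3,5-dimethoxybenzoic acid | COc1cc(C(=O)O)cc(OC)c1OCc1ccccc1
F2 | step 1 | 2-acetyl-3,4,5,6-tetramethoxyphenyl 4-benzyloxy-3,5-dimethoxybenzoate | CC(=O)c1c(OC(=O)c2cc(OC)c(OCc3ccccc3)c(OC)c2)c(OC)c(OC)c(OC)c1OC
F3 | step 1 | 1-(4-benzyloxy-3,5-dimethoxyphenyl)-3-(2-hydroxy-3,4,5,6-tetramethoxyphenyl)propane-1,3-dione | COc1cc(C(=O)CC(=O)c2c(O)c(OC)c(OC)c(OC)c2OC)cc(OC)c1OCc1ccccc1
F4 | step 2 | 2-(4-benzyloxy-3,5-dimethoxyphenyl)-3-bromo-5,6,7,8-tetramethoxychroman-4-one (racemic) | COc1cc(C2Oc3c(OC)c(OC)c(OC)c(OC)c3C(=O)C2Br)cc(OC)c1OCc1ccccc1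
F5 | step 3 | 4'-hydroxy-5,6,7,8,3',5'-hexamethoxyflavone | COc1cc(-c2cc(=O)c3c(OC)c(OC)c(OC)c(OC)c3o2)cc(OC)c1O
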